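# Proposed total synthesis of CNP0287617.1 by chromium carbene benzannulation on a bridged bicyclic alkene

## Analysis of the target

Locants used throughout: the benzo-fused bicyclo[3.2.1]octene core is C1 (quaternary bridgehead), C2 (CH2), C3 (C–CH3), C4 (=CH), C5 (methine bridgehead), C6 and C7 (the two arene ring-fusion carbons, C6 on C5 and C7 on C1) and C8 (quaternary one-carbon bridge). The cyclopentanone is C8–C1′(=O)–C2′(H)–C3′(H, isopropenyl)–C4′(H2). C9(=O) sits on C1, and C10(H2) links C9 to C2′.

- The hydroquinone (ring A) is fused through C6–C7 to a bicyclo[3.2.1]octene built from the five-membered ring B (C5–C6–C7–C1–C8) and the methylcyclohexene ring C (C1–C2–C3=C4–C5–C8).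
- The C1–C8 bond is shared with a second bicyclo[3.2.1] unit: the cyclohexane-1,4-dione ring D (C8–C1′–C2′–C10–C9–C1), bridged by the cyclopentanone ring E (C8–C1′–C2′–C3′–C4′).
- There are five stereocentres (C1, C5, C8, C2′, C3′). C1 and C5 are tied together by the bridge. At C8 the carbonyl arm C1′ lies over ring A and the CH2 arm C4′ over ring C. C2′ is dictated by ring D. The isopropenyl group on C3′ is exo, on the side of C5 and away from C9.
- Only three elements are therefore independent: the absolute configuration of C8, the face of C8 on which the C2–C4 bridge sits, and C3′.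
- Sensitive groups are the hydroquinone (air oxidation), the enolisable 1,4-diketone, and the isopropenyl group (acid isomerisation). C5 is benzylic and allylic but, being a bridgehead, cannot epimerise.
- The difficulty lies in the vicinal quaternary carbons C1 and C8, each a member of three rings, with five rings packed around them.
- The strategy rests on ring A. It touches the rest of the molecule only at C6 and C7, carries no stereocentre, and has its two oxygens on the arene carbons next to C6 and C7, para to each other. That is exactly the pattern produced when an alkenyl(alkoxy)carbene of chromium on a C6=C7 alkene takes up an alkyne and one CO.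

## Retrosynthetic reasoning

**34 to 32.** Only the two O–CH3 bonds are cut. The hydroquinone must be masked during enolate oxidation. Methyl ethers can be removed oxidatively through quinone 33 under conditions that spare ketones and alkenes, and reduction of 33 returns 34.

**32 to 31.** The C2′–C10 bond of ring D is cut, the bond between the two α-carbons of the 1,4-diketone. In 31 each ketone has only one enolisable α-carbon (C2′ or C10), because C8 and C1 are quaternary. The bis-enolate is therefore regiodefined, and C10 can reach only one face of C2′. The forward step is an intramolecular oxidative enolate coupling.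

**31 to 30 to 28.** These are protecting-group changes only: the two ketones return to their dioxolanes, the second O-methyl group is removed and the silyl group is put back. The ketals are needed because the carbene is made from an organolithium.

**28 to 26 and 27.** Ring A is taken apart into the C6=C7 alkenyl carbene 26, the alkyne 27 and one CO ligand. Three ring bonds are cut: carbene carbon to alkyne CH, silyl-bearing alkyne carbon to CO, and CO to C7. This is the place for the key disconnection because no stereocentre is involved and the para oxygens follow from the mechanism. The silyl group makes 27 a practical acetylene equivalent.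

**26 to 22 and 23.** The C6–carbene carbon bond is cut. The alkenyllithium from vinyl bromide 22 adds to a CO ligand of 23, and O-methylation of the acylmetalate completes the carbene.

**22 to 21 to 20 to 19 to 18.** The C3′–isopropenyl bond is cut (conjugate addition to enone 20). The isopropenyl group has to arrive after the hydroboration that functionalises C6, since borane would attack it first. Enone 20 comes from diketone 19 by dehydrogenation, and 19 from bis-ketal 18 by hydrolysis. The acetyl group on C1 shields one face of ring E and so sets C3′.

**18 to 17 to 16 to 15 to 14.** The vinyl bromide is traced to the C6 ketone 17 and the alcohol 16. The C3–CH3 bond is cut (cross-coupling of the enol triflate 15). The C6–O bond comes from hydroboration of C6=C7 in 14, where the other alkene is an unreactive enol triflate.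

**14 to 13 to 10 and 11.** The C1–C2 and C4–C5 bonds are cut: an oxyallyl cation from 11 adds across the cyclopentadiene 10 in a (4+3) cycloaddition. This forms the seven-membered ring and the quaternary C1 next to quaternary C8 in one operation. The spiro ketal carbon of 10 directs the face, which fixes C1 and C5 relative to C8.

**10 to 8 to 7.** The bond between the diene terminus and the ketal carbon is cut. Enone 7 has no α′-hydrogen and gives the linear dienyl triflate 8, onto which a masked acetyl group is coupled. The ring ketone must be a ketal, because a free acyl group on the spiro carbon of a cyclopentadiene would migrate by 1,5-shift.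

**7 to 6 to 5 to 4 to 3 to 1 and 2.** The enone C=C is cut by ring-closing metathesis of dienone 6. The vinyl ketone comes from the ester of 4 through amide 5. The quaternary carbon of 3 is made by asymmetric allylation of 1 with 2. This carbon becomes C8 and is the only stereocentre not set by substrate control.

## Alternatives that were turned down

**Alternative 1:** cation–enol closure across a spiro cycloheptadiene.
- Disconnection: the C5–C8 bond of the prenylated bridged ene-dione A1 is cut. This leads to A2, in which the ring D ene-dione (prenyl on C8–H) is spiro-linked at C1 to a benzocycloheptadienol.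
- Forward key step: Sc(OTf)3 ionises the C5 carbinol to a benzylic allylic cation, and the C8 enol closes across the seven-membered ring. Rings B and C form together.
- For: both carbinol epimers and both C8 epimers converge on one cation and one enol. The tether allows only the cis bridge. Ring D is present from the start, so no oxidative coupling is needed. No stoichiometric metal is used. On convergence and step count it is stronger than the chosen route.
- Against: the bond being formed makes quaternary C8 next to quaternary C1 through a weakly nucleophilic, hindered ene-dione enol. It competes with O-alkylation, capture of the cation by the prenyl alkene, proton loss to a benzocycloheptatriene, and tautomerisation of the ene-dione to a hydroquinone. A2 also needs its spiro quaternary C1 as a single enantiomer, and no simple way to it is apparent.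
- Comparison: the chosen route builds the congested C1/C8 pair early by cycloaddition on a small molecule and keeps the late ring-forming key step free of stereochemical questions.

**Alternative 2:** palladium allylic dearomatisation of a flat fluorenol.
- Disconnection: the C1–C2 bond of the bridged dienone A3 is cut. This leads to the fluorene A4, in which ring A and a 4-methoxyphenol are joined by a biaryl bond and by C5; C5 carries a CH(OCO2Me)C(CH3)=CH2 chain.
- Forward key step: Pd2(dba)3 with PPh3 forms the allyl complex, and the phenolate attacks its CH2 terminus through the ring-fusion ortho carbon. This dearomatises the phenol, creates quaternary C1 and closes ring C.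
- For: A4 is flat and can be assembled by cross-coupling in few steps. The key step is catalytic and delivers the whole benzobicyclo[3.2.1] core plus a dienone that maps onto ring D. On precursor accessibility it is clearly stronger.
- Against: C5–H of A4 is a doubly benzylic fluorenyl hydrogen and is acidic under phenolate conditions, so C5 cannot be carried as a defined stereocentre. With PPh3 A3 would be racemic. The attack must occur at an already substituted ortho carbon (C- versus O-allylation) and must bridge a planar fluorene. After A3, C8 is still sp2, so the quaternary C8, ring E and C3′ all remain to be made.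
- Comparison: the chosen route has C8 in place from its first step and a non-acidic C5.

**Alternative 3:** Lewis acid ene closure of the bridged cyclopentanone.
- Disconnection: the C2′–C3′ bond of the target bis(methyl ether) A5 is cut, leading back to A1. A5 is identical with 32 of the chosen route.
- Forward key step: Me2AlCl activates the ene-dione of A1, the prenyl alkene bonds through C3′ to C2′, and an allylic hydrogen is transferred. This closes ring E and leaves the isopropenyl group.
- For: it is atom-economical, sets C2′ and C3′ and delivers the isopropenyl group in one step, and leaves only the demethylation. In the end-game it is stronger than the chosen route.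
- Against: it depends on A1 and so inherits the problems of Alternative 1. The prenyl alkene can also reach C10 (six-membered closure). The Lewis acid opens cationic side paths (Prins closure, chloride capture, isomerisation to isopropylidene). The exo placement of the isopropenyl group is decided by a transition state that is not obviously biased.
- Comparison: the chosen route sets C3′ by a sterically controlled conjugate addition and closes ring D by a coupling whose regiochemistry and stereochemistry are fixed by structure.

Key step: step 19

## Route

Remark: the hydroboration in step 10 is drawn as giving the C6 endo alcohol. Its configuration and a minor C7 regioisomer are immaterial, because the carbinol carbon becomes the alkenyl carbon and a carbene at C6 or at C7 leads to the same dimethyl ether 30.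

Remark: the ligand antipode in step 1 is the one that delivers (R)-3. The enantiomeric purity should be checked at 3 and, if needed, raised by crystallisation of a later solid intermediate.

Step 1
Reactants: 1 methyl 2-oxocyclopentane-1-carboxylate; 2 prop-2-enyl acetate
Product: 3 methyl (R)-2-oxo-1-(prop-2-enyl)cyclopentane-1-carboxylate
Conditions: [Pd(C3H5)Cl]2 (1 mol %), DACH-phenyl Trost ligand (2.5 mol %), tetramethylguanidine, toluene, 0 °C
Reagents that add atoms: none
Why: Palladium-catalysed asymmetric allylic alkylation (Tsuji–Trost) of a cyclic β-keto ester enolate; the chiral diphosphine pocket differentiates the enolate faces and sets the quaternary carbon that becomes C8.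

Step 2
Reactants: 3 methyl (R)-2-oxo-1-(prop-2-enyl)cyclopentane-1-carboxylate
Product: 4 methyl (R)-6-(prop-2-enyl)-1,4-dioxaspiro[4.4]nonane-6-carboxylate
Conditions: HOCH2CH2OH, p-TsOH (cat.), benzene, reflux, Dean–Stark
Reagents that add atoms: ethane-1,2-diol, OCCO
Why: Acid-catalysed ketalisation with azeotropic removal of water; the ketal prevents 1,5-acyl migration once the neighbouring ring is a cyclopentadiene and later provides the steric bias for the cycloaddition.

Step 3
Reactants: 4 methyl (R)-6-(prop-2-enyl)-1,4-dioxaspiro[4.4]nonane-6-carboxylate
Product: 5 (R)-N-methoxy-N-methyl-6-(prop-2-enyl)-1,4-dioxaspiro[4.4]nonane-6-carboxamide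
Conditions: MeNH(OMe)·HCl, i-PrMgCl, THF, −20 °C to rt
Reagents that add atoms: N,O-dimethylhydroxylamine hydrochloride, CNOC.Cl
Why: Weinreb amide formation by aminolysis of the ester with the magnesium amide; the ester has no α-hydrogen, so the longer reaction time needed for this neopentyl position does no harm.

Step 4
Reactants: 5 (R)-N-methoxy-N-methyl-6-(prop-2-enyl)-1,4-dioxaspiro[4.4]nonane-6-carboxamide
Product: 6 (S)-1-[6-(prop-2-enyl)-1,4-dioxaspiro[4.4]nonan-6-yl]prop-2-en-1-one
Conditions: CH2=CHMgBr, THF, 0 °C; inverse quench into cold 1 M HCl
Reagents that add atoms: vinylmagnesium bromide, C=C[Mg]Br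
Why: Grignard addition to a Weinreb amide stops at the chelated tetrahedral intermediate; the acidic inverse quench releases the vinyl ketone and keeps the liberated amine from adding to it.

Step 5
Reactants: 6 (S)-1-[6-(prop-2-enyl)-1,4-dioxaspiro[4.4]nonan-6-yl]prop-2-en-1-one
Product: 7 (S)-6,6-(ethylenedioxy)spiro[4.4]non-2-en-1-one
Conditions: second-generation Grubbs catalyst (2 mol %), CH2Cl2, 40 °C
Reagents that add atoms: none
Why: Ring-closing metathesis of the enone and allyl alkenes gives the cyclopentenone with loss of ethene; the quaternary carbon holds the two alkenes close.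

Step 6
Reactants: 7 (S)-6,6-(ethylenedioxy)spiro[4.4]non-2-en-1-one
Product: 8 (S)-6,6-(ethylenedioxy)spiro[4.4]nona-1,3-dien-1-yl trifluoromethanesulfonate
Conditions: KN(SiMe3)2, THF, −78 °C; PhNTf2, −78 to 0 °C
Reagents that add atoms: N-phenylbis(trifluoromethanesulfonimide), O=S(=O)(N(c1ccccc1)S(=O)(=O)C(F)(F)F)C(F)(F)F
Why: The enone has no α′-hydrogen, so the base can only remove the γ-hydrogen of the ring CH2; O-triflation of the linear dienolate gives the cyclopentadienyl triflate (enol triflate formation).

Step 7
Reactants: 8 (S)-6,6-(ethylenedioxy)spiro[4.4]nona-1,3-dien-1-yl trifluoromethanesulfonate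
Product: 10 (S)-6,6-(ethylenedioxy)-1-(2-methyl-1,3-dioxolan-2-yl)spiro[4.4]nona-1,3-diene, via ethoxyvinyl diene 9 (not isolated)
Conditions: CH2=C(OEt)SnBu3, Pd(PPh3)4 (5 mol %), LiCl, THF, 65 °C; then HOCH2CH2OH, PPTS (cat.), CH2Cl2, 0 °C to rt
Reagents that add atoms: tributyl(1-ethoxyethenyl)stannane, CCCC[Sn](CCCC)(CCCC)C(=C)OCC; ethane-1,2-diol, OCCO
Why: Stille coupling of the dienyl triflate with an acetyl anion equivalent, then acid-catalysed exchange of the enol ether into the dioxolane; the two operations are telescoped because the 2-ethoxydiene is hydrolytically labile.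

Step 8
Reactants: 10 (S)-6,6-(ethylenedioxy)-1-(2-methyl-1,3-dioxolan-2-yl)spiro[4.4]nona-1,3-diene; 11 1,1,3,3-tetrabromopropan-2-one
Product: 13 bicyclo[3.2.1]oct-6-en-3-one bis-ketal (C1 bears the 2-methyl-1,3-dioxolan-2-yl group; C8 is the spiro carbon of a cyclopentanone ethylene ketal whose ketal carbon C1′ lies over C6=C7), via dibromo ketone 12 (not isolated)
Conditions: Zn–Cu couple, B(OEt)3, THF, −10 °C to rt; then Zn–Cu couple, NH4Cl, MeOH, rt
Reagents that add atoms: none
Why: Oxyallyl cation (4+3) cycloaddition onto the cyclopentadiene followed by zinc debromination; the cation adds to the diene face anti to the ketal carbon of the spiro ring, which sets C1 and C5 relative to C8 and places C1′ over the C6=C7 bridge.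

Step 9
Reactants: 13 bicyclo[3.2.1]oct-6-en-3-one bis-ketal
Product: 14 C3 enol triflate of 13 with the C3=C4 double bond (bicyclo[3.2.1]octa-3,6-dien-3-yl trifluoromethanesulfonate bis-ketal)
Conditions: LiN(i-Pr)2, THF, −78 °C; PhNTf2, −78 to 0 °C
Reagents that add atoms: N-phenylbis(trifluoromethanesulfonimide), O=S(=O)(N(c1ccccc1)S(=O)(=O)C(F)(F)F)C(F)(F)F
Why: Kinetic deprotonation by the bulky amide should occur at C4, next to the C5 methine, and not at C2, which is neopentyl to quaternary C1 and its dioxolane; O-triflation traps the enolate (enol triflate formation).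

Step 10
Reactants: 14 C3 enol triflate bis-ketal
Product: 15 6-endo-hydroxy enol triflate bis-ketal (C6–OH on the side of the C2–C4 bridge; C7 is CH2)
Conditions: BH3·THF, THF, 0 °C to rt; then 30% H2O2, aq. NaOAc, 0 °C to rt
Reagents that add atoms: hydrogen peroxide, OO
Why: Hydroboration–oxidation; the electron-poor enol triflate alkene is inert to borane, so the small BH3 adds only to C6=C7. Addition should occur from the endo face because the exo face is covered by the dioxolane on C1′, with boron at C6, away from quaternary C1.

Step 11
Reactants: 15 6-endo-hydroxy enol triflate bis-ketal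
Product: 16 3-methylbicyclo[3.2.1]oct-3-en-6-endo-ol bis-ketal
Conditions: MeMgBr (3 equiv), Fe(acac)3 (5 mol %), THF/NMP, −30 to 0 °C
Reagents that add atoms: methylmagnesium bromide, C[Mg]Br
Why: Iron-catalysed cross-coupling of an alkenyl triflate with a methyl Grignard reagent; the magnesium alkoxide of the free hydroxyl is a spectator and the position of the C3=C4 bond was fixed in step 9.

Step 12
Reactants: 16 3-methylbicyclo[3.2.1]oct-3-en-6-endo-ol bis-ketal
Product: 17 3-methylbicyclo[3.2.1]oct-3-en-6-one bis-ketal
Conditions: Dess–Martin periodinane, NaHCO3, CH2Cl2, rt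
Reagents that add atoms: none
Why: Dess–Martin oxidation of the secondary alcohol under buffered conditions that leave both ketals intact; the carbinol stereocentre of step 10 disappears.

Step 13
Reactants: 17 3-methylbicyclo[3.2.1]oct-3-en-6-one bis-ketal
Product: 18 6-bromo-3-methylbicyclo[3.2.1]octa-3,6-diene bis-ketal
Conditions: (PhO)3P, Br2, CH2Cl2, −60 °C; then Et3N and 17, −60 °C to reflux
Reagents that add atoms: bromine (as its adduct with triphenyl phosphite), BrBr
Why: Conversion of an enolisable ketone into a vinyl bromide by the triphenyl phosphite–bromine reagent through an enol phosphonium intermediate; only C7 can supply the hydrogen, so the bromide is regiodefined, and no free bromine is present to attack C3=C4.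

Step 14
Reactants: 18 6-bromo-3-methylbicyclo[3.2.1]octa-3,6-diene bis-ketal
Product: 19 1-acetyl-6-bromo-3-methylbicyclo[3.2.1]octa-3,6-diene with C8 spiro to cyclopentan-1′-one
Conditions: 1 M HCl, THF, 40 °C
Reagents that add atoms: water, O
Why: Acid-catalysed hydrolysis of both dioxolanes; the vinyl bromide and the trisubstituted alkene tolerate dilute aqueous acid.

Step 15
Reactants: 19 diketone vinyl bromide
Product: 20 1-acetyl-6-bromo-3-methylbicyclo[3.2.1]octa-3,6-diene with C8 spiro to cyclopent-2′-en-1′-one
Conditions: IBX, DMSO/fluorobenzene, 75 °C
Reagents that add atoms: none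
Why: IBX dehydrogenation of a ketone to the enone needs hydrogens on the α- and β-carbons; in 19 only C2′–C3′ qualifies, because the acetyl group has no β-hydrogen and C8 is quaternary.

Step 16
Reactants: 20 spiro cyclopentenone vinyl bromide
Product: 21 1-acetyl-6-bromo-3-methylbicyclo[3.2.1]octa-3,6-diene with C8 spiro to 3′-isopropenylcyclopentan-1′-one (isopropenyl on the side of C5 and anti to the acetyl group)
Conditions: CH2=C(CH3)MgBr, CuBr·SMe2 (20 mol %), TMSCl, THF, −78 °C; then 1 M HCl
Reagents that add atoms: isopropenylmagnesium bromide, CC(=C)[Mg]Br
Why: Copper-catalysed, TMSCl-accelerated conjugate addition; the nucleophile should enter C3′ from the enone face that looks toward C5–H, away from the acetyl group on C1, which sets C3′. The hindered methyl ketone and the vinyl bromide should not react at −78 °C.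

Step 17
Reactants: 21 3′-isopropenyl diketone vinyl bromide
Product: 22 6-bromo-3-methylbicyclo[3.2.1]octa-3,6-diene bis-ketal with 3′-isopropenyl
Conditions: Me3SiOCH2CH2OSiMe3, TMSOTf (cat.), CH2Cl2, −78 to −20 °C; pyridine quench
Reagents that add atoms: 1,2-bis(trimethylsilyloxy)ethane, C[Si](C)(C)OCCO[Si](C)(C)C
Why: Noyori ketalisation under aprotic conditions protects both hindered ketones again so that the organolithium chemistry of step 18 is possible; the low temperature keeps the isopropenyl group from isomerising.

Step 18
Reactants: 22 vinyl bromide bis-ketal; 23 hexacarbonylchromium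
Product: 26 pentacarbonylchromium (methoxy)carbene on C6 of the 3-methylbicyclo[3.2.1]octa-3,6-diene bis-ketal, via vinyllithium 24 (not isolated), via lithium acylchromate 25 (not isolated)
Conditions: t-BuLi (2.1 equiv), THF, −78 °C; Cr(CO)6, −78 to 0 °C; then MeOTf, CH2Cl2, 0 °C
Reagents that add atoms: methyl trifluoromethanesulfonate, COS(=O)(=O)C(F)(F)F
Why: Lithium–bromine exchange, addition of the alkenyllithium to a CO ligand of 23 and O-methylation of the acylmetalate: the standard Fischer route to alkenyl(methoxy)carbene complexes.

Step 19
Reactants: 26 pentacarbonylchromium (methoxy)carbene; 27 ethynyltrimethylsilane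
Product: 28 silylated 4-methoxyphenol bis-ketal (ring A fused at C6–C7; OCH3 on the arene carbon next to C6, OH on the carbon next to C7, SiMe3 ortho to OH)
Conditions: 27 (3 equiv), THF, 50 °C, degassed; then air, MeCN, rt
Reagents that add atoms: none
Why: Dötz benzannulation. Thermal loss of one CO lets 27 coordinate and insert into the chromium–carbene bond; CO insertion then gives a chromium-bound vinylketene, which closes onto C7 and tautomerises by shift of the C7 hydrogen to the phenol. The closest known reaction type is the benzannulation of cycloalkenyl(methoxy)carbene pentacarbonylchromium complexes with terminal and silyl alkynes, including bicyclic alkenyl carbenes obtained from Diels–Alder adducts of alkynyl carbenes. Ring A is closed by 6π-electrocyclisation of the dienylketene (bond from the ketene carbon to C7) after two intermolecular C–C bonds have been made at the metal. No stereocentre is formed. The para relation of the two oxygens is intrinsic, since the carbene carbon and the CO-derived carbon end up at opposite corners of the new ring. The silyl group should go next to the hydroxyl for steric reasons, but this does not matter after step 20, and a partial shift of silicon from carbon to oxygen converges there as well. Phenol formation over cyclopentannulation is favoured by the alkenyl (not aryl) carbene, the methoxy group and THF as solvent. The isopropenyl and C3=C4 alkenes should not react with the carbene at 50 °C.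

Step 20
Reactants: 28 silylated 4-methoxyphenol bis-ketal
Product: 30 1,4-dimethoxyarene bis-ketal, via methoxyphenol 29 (not isolated)
Conditions: Bu4NF, THF, 50 °C; then MeI, rt
Reagents that add atoms: iodomethane, CI
Why: Fluoride-induced ipso-protodesilylation of the ortho-silylphenol through its phenoxide (an O-silyl isomer would be cleaved even faster), then Williamson methylation of the ammonium phenoxide; both ring A oxygens are masked before the enolate chemistry.

Step 21
Reactants: 30 1,4-dimethoxyarene bis-ketal
Product: 31 1,4-dimethoxyarene diketone (acetyl on C1, cyclopentan-1′-one on C8)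
Conditions: 1 M HCl, THF, rt to 40 °C
Reagents that add atoms: water, O
Why: Acid-catalysed hydrolysis of both dioxolanes frees the two ketones; dilute acid at moderate temperature should leave the isopropenyl group and the aryl ethers untouched.

Step 22
Reactants: 31 1,4-dimethoxyarene diketone
Product: 32 pentacyclic bis(methyl ether) of the target
Conditions: LiN(i-Pr)2 (2.3 equiv), THF, −78 °C; CuCl2 (2.5 equiv), DMF, −78 °C to rt
Reagents that add atoms: none
Why: Intramolecular oxidative coupling of a ketone bis-enolate with CuCl2 (Saegusa-type 1,4-diketone synthesis); each ketone can enolise only toward C2′ or C10, and C10 can reach C2′ only from the face turned toward C1, so ring D closes with the C2′ configuration of the target.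

Step 23
Reactants: 32 pentacyclic bis(methyl ether)
Product: 34 CNP0287617.1, via quinone 33 (not isolated)
Conditions: (NH4)2Ce(NO3)6, MeCN/H2O, 0 °C; then aq. Na2S2O4, EtOAc, under N2
Reagents that add atoms: water, O
Why: Oxidative demethylation of the 1,4-dimethoxyarene gives the quinone, whose oxygens come from water, and dithionite reduces it to the hydroquinone in the work-up; the bridgehead C5 cannot tautomerise to a quinone methide.

## Compound list

1 | methyl 2-oxocyclopentane-1-carboxylate | COC(=O)C1CCCC1=O | starting material
2 | prop-2-enyl acetate | CC(=O)OCC=C | starting material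
3 | methyl (R)-2-oxo-1-(prop-2-enyl)cyclopentane-1-carboxylate | O=C1CCC[C@]1(CC=C)C(=O)OC | intermediate
4 | methyl (R)-6-(prop-2-enyl)-1,4-dioxaspiro[4.4]nonane-6-carboxylate | O1CCOC12CCC[C@]2(CC=C)C(=O)OC | intermediate
5 | (R)-N-methoxy-N-methyl-6-(prop-2-enyl)-1,4-dioxaspiro[4.4]nonane-6-carboxamide | O1CCOC12CCC[C@]2(CC=C)C(=O)N(C)OC | intermediate
6 | (S)-1-[6-(prop-2-enyl)-1,4-dioxaspiro[4.4]nonan-6-yl]prop-2-en-1-one | O1CCOC12CCC[C@]2(CC=C)C(=O)C=C | intermediate
7 | (S)-6,6-(ethylenedioxy)spiro[4.4]non-2-en-1-one | O1CCOC12CCC[C@@]23CC=CC3=O | intermediate
8 | (S)-6,6-(ethylenedioxy)spiro[4.4]nona-1,3-dien-1-yl trifluoromethanesulfonate | O1CCOC12CCC[C@@]23C=CC=C3OS(=O)(=O)C(F)(F)F | intermediate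
9 | (S)-1-(1-ethoxyethenyl)-6,6-(ethylenedioxy)spiro[4.4]nona-1,3-diene | O1CCOC12CCC[C@@]23C=CC=C3C(=C)OCC | intermediate
10 | (S)-6,6-(ethylenedioxy)-1-(2-methyl-1,3-dioxolan-2-yl)spiro[4.4]nona-1,3-diene | CC1(OCCO1)C2=CC=C[C@@]23CCCC34OCCO4 | intermediate
11 | 1,1,3,3-tetrabromopropan-2-one | BrC(Br)C(=O)C(Br)Br | starting material
12 | 2,4-dibromo derivative of 13 (mixture of bromide epimers) | CC1(OCCO1)[C@]23C(Br)C(=O)C(Br)[C@H](C=C2)[C@@]35CCCC56OCCO6 | intermediate
13 | bicyclo[3.2.1]oct-6-en-3-one bis-ketal (C1 dioxolanyl; C8 spiro; C1′ ketal carbon over C6=C7) | CC1(OCCO1)[C@]23CC(=O)C[C@H](C=C2)[C@@]35CCCC56OCCO6 | intermediate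
14 | C3 enol triflate of 13 (C3=C4) | CC1(OCCO1)[C@]23CC(OS(=O)(=O)C(F)(F)F)=C[C@H](C=C2)[C@@]35CCCC56OCCO6 | intermediate
15 | 6-endo-hydroxy enol triflate bis-ketal | CC1(OCCO1)[C@]23CC(OS(=O)(=O)C(F)(F)F)=C[C@H]([C@H](O)C2)[C@@]35CCCC56OCCO6 | intermediate
16 | 3-methylbicyclo[3.2.1]oct-3-en-6-endo-ol bis-ketal | CC1(OCCO1)[C@]23CC(C)=C[C@H]([C@H](O)C2)[C@@]35CCCC56OCCO6 | intermediate
17 | 3-methylbicyclo[3.2.1]oct-3-en-6-one bis-ketal | CC1(OCCO1)[C@]23CC(C)=C[C@H](C(=O)C2)[C@@]35CCCC56OCCO6 | intermediate
18 | 6-bromo-3-methylbicyclo[3.2.1]octa-3,6-diene bis-ketal | CC1(OCCO1)[C@]23CC(C)=C[C@H](C(Br)=C2)[C@@]35CCCC56OCCO6 | intermediate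
19 | 1-acetyl-6-bromo-3-methyl diene, C8 spiro to cyclopentan-1′-one | CC(=O)[C@]23CC(C)=C[C@H](C(Br)=C2)[C@@]35CCCC5=O | intermediate
20 | 1-acetyl-6-bromo-3-methyl diene, C8 spiro to cyclopent-2′-en-1′-one | CC(=O)[C@]23CC(C)=C[C@H](C(Br)=C2)[C@@]35CC=CC5=O | intermediate
21 | 1-acetyl-6-bromo-3-methyl diene, C8 spiro to 3′-isopropenylcyclopentan-1′-one (isopropenyl on the C5 side) | CC(=O)[C@]23CC(C)=C[C@H](C(Br)=C2)[C@@]35C[C@H](C(C)=C)CC5=O | intermediate
22 | 6-bromo-3-methyl diene bis-ketal with 3′-isopropenyl | CC1(OCCO1)[C@]23CC(C)=C[C@H](C(Br)=C2)[C@@]35C[C@H](C(C)=C)CC56OCCO6 | intermediate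
23 | hexacarbonylchromium | O=C=[Cr](=C=O)(=C=O)(=C=O)(=C=O)=C=O | starting material
24 | C6 alkenyllithium of the bis-ketal | CC1(OCCO1)[C@]23CC(C)=C[C@H](C([Li])=C2)[C@@]35C[C@H](C(C)=C)CC56OCCO6 | intermediate
25 | lithium acylpentacarbonylchromate of the bis-ketal | [Li+].CC1(OCCO1)[C@]23CC(C)=C[C@H](C(=C2)C([O-])=[Cr](=C=O)(=C=O)(=C=O)(=C=O)=C=O)[C@@]35C[C@H](C(C)=C)CC56OCCO6 | intermediate
26 | pentacarbonylchromium alkenyl(methoxy)carbene of the bis-ketal (carbene on C6) | CC1(OCCO1)[C@]23CC(C)=C[C@H](C(=C2)C(OC)=[Cr](=C=O)(=C=O)(=C=O)(=C=O)=C=O)[C@@]35C[C@H](C(C)=C)CC56OCCO6 | intermediate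
27 | ethynyltrimethylsilane | C#C[Si](C)(C)C | starting material
28 | silylated 4-methoxyphenol bis-ketal | CC1(OCCO1)[C@]23CC(C)=C[C@H](c4c(OC)cc([Si](C)(C)C)c(O)c42)[C@@]35C[C@H](C(C)=C)CC56OCCO6 | intermediate
29 | 4-methoxyphenol bis-ketal | CC1(OCCO1)[C@]23CC(C)=C[C@H](c4c(OC)ccc(O)c42)[C@@]35C[C@H](C(C)=C)CC56OCCO6 | intermediate
30 | 1,4-dimethoxyarene bis-ketal | CC1(OCCO1)[C@]23CC(C)=C[C@H](c4c(OC)ccc(OC)c42)[C@@]35C[C@H](C(C)=C)CC56OCCO6 | intermediate
31 | 1,4-dimethoxyarene diketone | CC(=O)[C@]23CC(C)=C[C@H](c4c(OC)ccc(OC)c42)[C@@]35C[C@H](C(C)=C)CC5=O | intermediate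
32 | pentacyclic bis(methyl ether) of the target | C=C(C)[C@H]1C[C@@]23C(=O)[C@@H]1CC(=O)[C@@]21CC(C)=C[C@@H]3c2c(OC)ccc(OC)c21 | intermediate
33 | pentacyclic quinone | C=C(C)[C@H]1C[C@@]23C(=O)[C@@H]1CC(=O)[C@@]21CC(C)=C[C@@H]3C2=C1C(=O)C=CC2=O | intermediate
34 | CNP0287617.1 | C=C(C)[C@H]1C[C@@]23C(=O)[C@@H]1CC(=O)[C@@]21CC(C)=C[C@@H]3c2c(O)ccc(O)c21 | target

## Step count and least certain steps

Total: 23 steps. Longest linear sequence: 23 steps (from 1; everything else is a commercial reagent).

**Step 19 (key step).**
- Risk: the chromium-centred events after alkyne insertion (CO insertion, electrocyclisation) may be slowed because both faces of C6=C7 are shielded, by the dioxolane on C1′ above and by ring C below. Cyclopentannulation, furan formation or simple decomposition of the carbene could then overtake phenol formation.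
- Fallback: generate the same dienylketene without chromium, setting out from 22 and coming back at 29.
  - Lithium–bromine exchange on 22 and carboxylation with CO2 give the enoic acid F1.
  - Activation with carbonyldiimidazole and reaction with Mg(O2CCH2CO2Et)2 give the β-keto ester F2.
  - O-methylation (Me2SO4, K2CO3, DMF) gives the (E)-β-methoxy dienoate F3, whose ester is cis to C6.
  - Saponification (LiOH) gives the β-methoxy dienoic acid F4.
  - The mixed anhydride with 2,4,6-trichlorobenzoyl chloride and Et3N in hot toluene should eliminate to the ketene, which undergoes 6π-electrocyclisation onto C7 and tautomerises to 29. This is methylated as in step 20.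

**Step 8.**
- Risk: ring closure at the substituted diene terminus, which creates quaternary C1 beside quaternary C8, may be slow. The intermediate could then collapse by (3+2) closure or proton loss, and zinc bromide may ionise the dienylic ketal. Facial control could also be incomplete.
- Fallback: a cyclopropanation–Cope sequence, setting out from 10 and coming back at 16.
  - Rh2(OAc)4-catalysed cyclopropanation of the less substituted double bond of 10 with methyl 2-diazo-3-methylbut-3-enoate, then Cope rearrangement of the cis-divinylcyclopropane in the flask, gives the dienyl ester F5. The C1–C2 bond is formed intramolecularly and the methyl alkene is placed unambiguously.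
  - Saponification gives the acid F6.
  - Barton decarboxylation (N-hydroxypyridine-2-thione ester, t-BuSH, light) gives the 3-methyl diene F7.
  - Hydroboration with 9-BBN and oxidation should take the strained disubstituted C6=C7 in preference to the trisubstituted C3=C4 and give 16.

**Step 9.**
- Risk: deprotonation at C2, possibly helped by lithium coordination to the neighbouring dioxolane, would give the regioisomeric enol triflate.
- Fallback: from 13 to 14 under reagent control. The two α-methylene groups of 13 are quasi-enantiotopic, and a chiral lithium amide (lithium bis(1-phenylethyl)amide of the matching antipode with LiCl, then PhNTf2) is known to distinguish them in bicyclo[3.2.1]octan-3-ones. No new compound arises (F0).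

**Step 10.**
- Risk: addition of borane to an alkene shielded on both faces may be slow, leaving time for attack on the triflate or the ketals.
- Fallback: from 14 to 15 by epoxidation and reductive opening. m-CPBA should oxidise only C6=C7 (the enol triflate is deactivated) to the epoxide F8. Titanocene-mediated radical opening (Cp2TiCl, 1,4-cyclohexadiene) then gives 15 or its C7 regioisomer, which serves equally.

**Step 16.**
- Risk: facial discrimination at C3′ may be insufficient, since the controlling acetyl group is three bonds away.
- Fallback: from 20 to 21 under catalyst control. Rhodium-catalysed 1,4-addition of potassium isopropenyltrifluoroborate with [Rh(cod)Cl]2 and the BINAP antipode that reinforces the substrate bias. No new compound arises (F0).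

**Step 22.**
- Risk: intermolecular coupling, α-chlorination by CuCl2, or failure of the two enolate carbons to meet because ring D must close in a strained bicyclic geometry.
- Fallback: from 31 to 32 through the silyl bis-enol ether. TMSOTf and Et3N convert 31 into the bis(trimethylsilyl enol ether) F9, which is coupled by one-electron oxidation (Cu(OTf)2, Cu2O, MeCN). If an oxidant is used that also attacks ring A, quinone 33 results and is reduced as in step 23.

## Further compounds

F1 | step 19 | C6 enoic acid of the bis-ketal | CC1(OCCO1)[C@]23CC(C)=C[C@H](C(=C2)C(=O)O)[C@@]35C[C@H](C(C)=C)CC56OCCO6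
F2 | step 19 | C6 β-keto ethyl ester of the bis-ketal | CC1(OCCO1)[C@]23CC(C)=C[C@H](C(=C2)C(=O)CC(=O)OCC)[C@@]35C[C@H](C(C)=C)CC56OCCO6
F3 | step 19 | (E)-β-methoxy dienoate (ester cis to C6) | CC1(OCCO1)[C@]23CC(C)=C[C@H](C(=C2)/C(OC)=C\C(=O)OCC)[C@@]35C[C@H](C(C)=C)CC56OCCO6
F4 | step 19 | (E)-β-methoxy dienoic acid | CC1(OCCO1)[C@]23CC(C)=C[C@H](C(=C2)/C(OC)=C\C(=O)O)[C@@]35C[C@H](C(C)=C)CC56OCCO6
F5 | step 8 | methyl 3-methylbicyclo[3.2.1]octa-3,6-diene-4-carboxylate bis-ketal | CC1(OCCO1)[C@]23CC(C)=C(C(=O)OC)[C@H](C=C2)[C@@]35CCCC56OCCO6
F6 | step 8 | 3-methylbicyclo[3.2.1]octa-3,6-diene-4-carboxylic acid bis-ketal | CC1(OCCO1)[C@]23CC(C)=C(C(=O)O)[C@H](C=C2)[C@@]35CCCC56OCCO6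
F7 | step 8 | 3-methylbicyclo[3.2.1]octa-3,6-diene bis-ketal | CC1(OCCO1)[C@]23CC(C)=C[C@H](C=C2)[C@@]35CCCC56OCCO6
F0 | step 9 | none | none
F8 | step 10 | 6,7-epoxide of 14 (endo face) | CC1(OCCO1)[C@]23CC(OS(=O)(=O)C(F)(F)F)=C[C@H](C4OC42)[C@@]35CCCC56OCCO6
F0 | step 16 | none | none
F9 | step 22 | bis(trimethylsilyl enol ether) of 31 | C=C(O[Si](C)(C)C)[C@]23CC(C)=C[C@H](c4c(OC)ccc(OC)c42)[C@@]35C[C@H](C(C)=C)C=C5O[Si](C)(C)C
A1 | alternative 1 | prenylated bridged ene-dione | CC(C)=CC[C@@]23C(=O)C=CC(=O)[C@@]21CC(C)=C[C@@H]3c2c(OC)ccc(OC)c21
A2 | alternative 1 | spiro benzocycloheptadienol ene-dione (carbinol and C8–H epimers) | CC(C)=CCC2C(=O)C=CC(=O)[C@@]21CC(C)=CC(O)c2c(OC)ccc(OC)c21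
A3 | alternative 2 | bridged 4-methoxycyclohexa-2,4-dienone | COC1=C2[C@@H]3C=C(C)C[C@@]2(C(=O)C=C1)c1c(OC)ccc(OC)c13
A4 | alternative 2 | fluorenyl phenol allylic carbonate (stereocentres undefined) | COC(=O)OC(C(C)=C)C1c2c(OC)ccc(O)c2-c2c(OC)ccc(OC)c21
A5 | alternative 3 | target bis(methyl ether), identical with 32 | C=C(C)[C@H]1C[C@@]23C(=O)[C@@H]1CC(=O)[C@@]21CC(C)=C[C@@H]3c2c(OC)ccc(OC)c21
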